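All runs are calculated with made-up constants, and the scatter is random.

Whatever these flasks do, the charge of D and E stays among D, E, Q and Z, so the 4 shares add to 100, and a late reading tells you how that sum is divided.

| flask | D | E | remark | time |
|---|---|---|---|---|
| autumn | 0.050 M | 0.025 M (fed, over 15 h) | run made earlier; the fed solution adds 0.20 times the starting volume |  |
| midnight | 0.050 M | 0.10 M (fed, over 15 h) | run made earlier; the fed solution adds 0.20 times the starting volume |  |
| dusk | 0.10 M | 0.050 M (fed, over 15 h) | run made earlier; the fed solution adds 0.20 times the starting volume |  |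
| flask | 0.050 M | 0.0500 M (fed, over 15 h) | the fed solution adds 0.20 times the starting volume | 15 d |

| run | time / d | D / % | Q / % | Z / % |
|---|---|---|---|---|
| autumn | 4.00 | 2 | 86 | 14 |
| autumn | 8.00 | 0 | 83 | 16 |
| autumn | 10.0 | 0 | 85 | 10 |
| autumn | 15.0 | 0 | 89 | 10 |
| autumn | 20.0 | 2 | 85 | 10 |
| midnight | 1.67 | 10 | 45 | 26 |
| midnight | 5.00 | 1 | 87 | 16 |
| midnight | 8.00 | 0 | 88 | 15 |
| midnight | 12.0 | 1 | 86 | 11 |
| midnight | 20.0 | 0 | 87 | 14 |
| dusk | 1.67 | 6 | 52 | 19 |
| dusk | 5.00 | 0 | 86 | 14 |
| dusk | 8.00 | 1 | 84 | 8 |
| dusk | 12.0 | 0 | 88 | 12 |
| dusk | 20.0 | 2 | 88 | 14 |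

(standard deviation of a reading: 2 percentage points)

1. why nothing more happens at 15 d, or that something still does (E counts as not reacted) (all of D has reacted / it is still moving / forward and back rates have come level)
2. conversion of D and E together at 15 d
3. amount of Q at 15 d, in percent of the D and E together charged
4. amount of Z at 15 d, in percent of the D and E together charged

- amounts are per litre of the starting volume; all of the dose is in the solution fed
- in a conversion E counts as not yet reacted
- the reaction counts as stopped when no species that holds the D and E together changes by six tenths of a point or more over the second half of the time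
- a reading of D is of its free form alone

Read the table downwards. In the midnight run Z stands at 26% at 1.67 d, beside Q at 45%; by 8.00 d it reads 15%, beside 88%. From 8.00 d on, no trend stands out by eye, so replace each curve by its mean. Those 10 rows give Z 12.0%, Q 86.3% and D 0.600%, each mean uncertain by 0.63 percentage points.

Call the result the late share, cZ/(cQ+cZ) taken from those means: 12.2%.

Now check what the replacement costs. Z averages 13.0% over the 3 readings at 8.00 d and 12.7% at 20.0 d. That gap of 0.33 points is smaller than the 1.6 points that scatter alone gives such a difference. Then compare columns: the autumn run, with E to D at 0.500, averages Z 11.5%, and the midnight run, at 2.00, averages 13.3%. The new flask, at 1.00, lies between them, and 15 d lies inside the window.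

D's mean is within its own error of zero, and E was not read, but the means of D, Q and Z add up to 98.9%, so I reckon with both at zero. My reckoning for the flask: D has reacted to the end, Z 12.2%, Q 87.8%.

The forecast gives conversion 99.5%, Q 86.5% and Z 12.8%, but differs from me on the ending, naming forward and back rates have come level and setting that against “a reaction that simply ran out of reagent”.

The flask gives conversion >99.9%, Q 87.0% and Z 13.0%, with the ending all of D has reacted: D stands at 0% at 15.0 d.

    D ⇌ E, settled at all times (K = 2.40)
    D → Q (k = 0.0150 h⁻¹)
    E → Z (k = 0.0460 h⁻¹)
    Q ⇌ Z (K = 0.150, k = 0.00960 h⁻¹)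

The flask's Z lies 0.80 points above your late share, about 1.32 errors of the mean. The return of Z to Q puts that share under thermodynamic control: without it, the same flask holds Z at 99.5% instead of 13.0% at 15 d. Read at 4.0 d, ahead of the window, the flask holds Z 15.1% beside Q 81.6%, where the late share allots Z 11.8%.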